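The readings come from a simulation for substances that don't exist.

A small charge of substrate, 42 mM, stands against twice as much coupling partner in the blue run, so if the two pair one to one, substrate is the limiting reagent on paper. Friday's flask repeats those charges.

| flask | substrate | coupling partner | remark | time |
|---|---|---|---|---|
| blue | 42 mM | 84 mM | run made earlier |  |
| amber | 42 mM | 42 mM | run made earlier |  |
| ochre | 42 mM | 63 mM | run made earlier |  |
| violet | 63 mM | 84 mM | run made earlier |  |
| Wednesday's | 42 mM | 84.0 mM (fed, over 1.0 h) | all else is in the flask from the start; the feed brings no volume worth counting | 5.0 h |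
| Friday's | 42 mM | 84.0 mM | everything together at the start | 5.0 h |
| Saturday's | 42 mM (fed, over 1.0 h) | 84.0 mM | all else is in the flask from the start; the feed brings no volume worth counting | 5.0 h |
| Sunday's | 42 mM (in portions, 5, over 1.0 h) | 84.0 mM | first portion at the start, last at 1.0 h | 5.0 h |

| run | time / h | target / % | substrate / % |
|---|---|---|---|
| blue | 0.250 | 10.7 | 85.9 |
| blue | 0.500 | 15.8 | 79.2 |
| blue | 1.33 | 25.9 | 61.6 |
| blue | 3.00 | 29.4 | 44.5 |
| amber | 0.833 | 13.2 | 80.3 |
| amber | 1.50 | 19.5 | 72.2 |
| amber | 2.50 | 20.1 | 63.9 |
| amber | 3.00 | 20.5 | 59.9 |
| ochre | 0.417 | 11.1 | 85.8 |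
| ochre | 1.00 | 18.1 | 72.0 |
| ochre | 2.00 | 24.3 | 58.0 |
| ochre | 3.00 | 24.6 | 48.9 |
| violet | 0.833 | 18.8 | 72.6 |
| violet | 1.50 | 20.8 | 61.5 |
| violet | 2.50 | 22.9 | 49.4 |
| violet | 3.00 | 23.0 | 44.0 |

(readings scatter by 1 percentage point)



* which flask leads in amount of target, in percent of the substrate charged ("all alike" within 1.5 percentage points) (Wednesday's / Friday's / Saturday's / Sunday's / all alike)
* how much target is there at the end, in percent of the substrate charged: Wednesday's
* how much target is there at the end, in percent of the substrate charged: Friday's
* how much target is there at the end, in percent of the substrate charged: Saturday's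
* how much target is there at the end, in percent of the substrate charged: Sunday's

Turn the question round. For Wednesday's slow feed of partner to lose to Friday's single charge, a waiting partner molecule would have to be safe, leaving through substrate and no other way. Follow one such molecule and call χ the share of the partner charge that has met substrate. Its ceiling is the substrate lost over the partner charged, which by 3.00 h in the blue run reads 27.7%.

If partner were safe, at least 72.2% would still stand, and target gained per hour per unit of substrate should hold up about as well. Between the first interval and the interval ending at 1.33 h, that rate kept 37.5%, far less. Some of that fall may be scatter. In the amber run, with half the partner, it kept 70.5%, more. So I read partner as leaving faster the more of it stands, by meeting itself. A feed holds its level down, so my order is Wednesday's, Friday's, then Saturday's and Sunday's, where partner waits for substrate still to come.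

The forecast differs: it names Friday's with 30%, then 28.5% for Sunday's, 28% for Saturday's and 19.5% for Wednesday's, holding that “Feeding partner starves the catalyst while it dies”.

    substrate + coupling partner → target (k = 0.00170 L mol⁻¹ s⁻¹)
    substrate + coupling partner → isomer of the product (k = 1.10 × 10⁻⁴ L mol⁻¹ s⁻¹)
    substrate + coupling partner → second isomer (k = 1.50 × 10⁻⁴ L mol⁻¹ s⁻¹)
    2 coupling partner → homo dimer (k = 0.00200 L mol⁻¹ s⁻¹)
    substrate + target → side product (k = 0.00150 L mol⁻¹ s⁻¹)

Wednesday's leads with 32.1%, against 29.6% for Friday's, 23.9% for Saturday's and 24.1% for Sunday's. Against substrate as charged, by its three steps together, a partner molecule has a half-life of 2.34 h; against itself at 84.0 mM its first half-life is 0.827 h, shorter than that. The ceiling on χ read 27.7% at 3.00 h in the blue run, and Friday's substrate loss puts it at 32.9% at 5.00 h. Take from each charge what stands free and two for each homo dimer at that time, and χ comes to 25.6% in Friday's, below that ceiling, and to 20.9% in Saturday's.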